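The data are calculated for substances that don't exist; the scatter is artificial.

If the starting material goes by itself, that part of its fall stays the same when the catalyst changes, and this is what I try to pull out of the runs.

| flask | starting material | coupling partner | free catalyst | time |
|---|---|---|---|---|
| ochre | 250 mM | 500 mM | 13.0 mM |  |
| green | 100 mM | 350 mM | 13.0 mM |  |
| teal | 250 mM | 500 mM | 26.0 mM |  |
| red | 250 mM | 1000 mM | 13.0 mM |  |
| blue | 500 mM | 500 mM | 4.30 mM | 8.1 h |

- ochre run (time / h: [starting material] / mM): 1.4: 132.0; 2.7: 69.1; 4.0: 34.5; 5.4: 15.4; 6.8: 6.5; 8.1: 2.6
- green run (time / h: [starting material] / mM): 1.4: 48.1; 2.7: 21.9; 4.0: 14.1; 5.4: 4.3; 6.8: 0.9; 8.1: 0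
- teal run (time / h: [starting material] / mM): 1.4: 99.9; 2.7: 37.2; 4.0: 11.0; 5.4: 4.0; 6.8: 0; 8.1: 0
- red run (time / h: [starting material] / mM): 1.4: 119.2; 2.7: 56.5; 4.0: 26.0; 5.4: 10.8; 6.8: 3.2; 8.1: 2.4

(scatter of a reading: 1 mM)

- the exponent of [free catalyst] in the starting rate at the charge of the ochre run (at the point where two percent of the starting material have become product)
- the exponent of [coupling partner] in the starting rate at the charge of the ochre run (at the point where two percent of the starting material have become product)
- starting material in the blue run at 8.1 h, as a share of the starting material charged
- which of these the readings show (the substrate is lost by itself / the catalyst dies in pairs / the product decays / nothing beyond the main steps)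

- Overall: starting material + coupling partner -> product, with free catalyst as catalyst.
- Constant volume, constant temperature.
- "The second partner" is coupling partner.
- An order is taken over about fifteen percent of the charge, up and down.

Write S for [starting material] and k for the slope of ln S against time, a pseudo-first-order constant. Suppose k is a self-loss constant k_L plus a main part proportional to free catalyst. Teal has twice the catalyst of ochre, so k_L = 2·k_O − k_T, with O for ochre and T for teal.

Up to 4.0 h, ochre gives 0.495 h⁻¹ and teal 0.781 h⁻¹, so k_L would be 0.209 h⁻¹. I distrust that, since equal times are unequal flasks: at 4.0 h teal reads 11.0 mM and ochre 34.5 mM, and k changes as S falls.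

So I let S be the clock and compare windows around the same S. Ochre from 2.7 h to 5.4 h is centred on 32.6 mM and gives k_O = 0.556 h⁻¹. Teal from 1.4 h to 4.0 h is centred on 33.1 mM and gives k_T = 0.849 h⁻¹. That makes k_L = 0.263 h⁻¹.

Is this scatter? The low readings put about 0.0595 h⁻¹ on it, so k_L stands 4.42 of those above zero. Could dying catalyst imitate it? Ochre's first stretch gives 0.456 h⁻¹, less than the later 0.556 h⁻¹, so k does not fall along that run; but something else may be raising k as S drops, so this does not rule dying catalyst out, and the doubt stays open.

Dividing rates removes both S and time: k_L/k is the share of the fall that goes by itself. For blue, the catalyst is 0.331 of ochre's. Ochre's main part runs from 0.193 h⁻¹ early to 0.293 h⁻¹ later, so scaled and added to k_L these give 0.327 h⁻¹ and 0.360 h⁻¹. Those leave 7.07% and 5.41% at 8.1 h. But blue starts with as much starting material as partner, outside ochre's range, and the proportionality to catalyst is my assumption. In this scaling k_L enters with weight 0.669, since the main part shifts the opposite way, so its scatter would multiply the answer by 1.38. I commit to the middle, 6.19%, with the self-loss as what the readings show.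

The forecast gives 1 for catalyst, 0.52 for partner and 7% for blue, and says “so the substrate is being lost by itself”.

The blue flask holds 6.62% at 8.1 h; the orders are 0.86 and 0.62, and the answer is that the substrate is lost by itself. The fit with the true steps forecasts 6.32% for blue, and the fit with nothing beyond the main steps 49.7%; the fit in which the catalyst dies in pairs leaves a root mean square residual of 7.3 in units of the scatter.

    free catalyst + starting material → loaded catalyst + by-product (32.08 L mol⁻¹ h⁻¹)
    loaded catalyst + coupling partner → product + free catalyst (8.172 L mol⁻¹ h⁻¹)
    starting material → decomposed substrate (0.2714 h⁻¹)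

That blue value means an average k of 0.335 h⁻¹, of which k_L, 0.263 h⁻¹, is a share of 78.5%. In the green run, k_L times the trapezoid area under the readings of S up to 8.1 h gives about 50.0 mM lost by itself out of the 100 mM charged, and green's product comes to half of that charge at 7.37 h.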